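**Assumption:** the SMILES is read as drawn, i.e. (1R,4R,5S,9S,11R,14R): trans ring fusion, a cis (Z-olefin-derived) 4,5-epoxide, the C-12 chain on C-11 syn to H-1. Caryophyllane locants are used for all intermediates (C-1/C-9 ring fusion, C-4/C-5 epoxide, C-8 methylidene carbon, C-10/C-11 cyclobutane, C-12 to C-15 side chain).

## Retrosynthetic overview

1. Target ⇐ peracid epoxidation of the Z-4,5-olefin and methylenation of the C-8 ketone of a trans-fused bicyclo[7.2.0]undec-4-en-8-one.
2. Nine-membered ring ⇐ light-driven three-carbon radical ring expansion of a bicyclo[4.2.0]octan-2-one (forms C-7–C-8, cleaves C-4–C-8, expels PhS• to leave the Z olefin).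
3. C-11 quaternary centre and side chain ⇐ Mn–H/Ni hydroalkylation of a methylenecyclobutane with a primary iodide made from (R)-α-hydroxy-γ-butyrolactone (C-14 bought).
4. Cyclobutane ⇐ intramolecular enolate alkylation of 10-chlorocarvone; C-1 is bought in (R)-carvone and relays C-9, C-11, C-4 and C-5.
5. Ring order: six-membered ring (bought) → four-membered ring → nine-membered ring (by expansion of the six) → oxirane.

## Route

**Step 1**
Reactants: 1 (R)-(−)-carvone
Product: 2 (5R)-5-(3-chloroprop-1-en-2-yl)-2-methylcyclohex-2-en-1-one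
Conditions: Ca(OCl)2, CO2 (dry ice), CH2Cl2/H2O, 0 °C
Reagents that add atoms: calcium hypochlorite, [Ca+2].[O-]Cl.[O-]Cl
Why: Ene-type allylic chlorination by HOCl attacks only the electron-rich isopropenyl group (the enone olefin is electron-poor) and leaves the bought stereocentre untouched.

**Step 2**
Reactants: 2 (5R)-5-(3-chloroprop-1-en-2-yl)-2-methylcyclohex-2-en-1-one
Product: 4 (1R,6R)-3-methyl-7-methylidenebicyclo[4.2.0]oct-3-en-2-one, via lithium dienolate 3 (not isolated)
Conditions: LiN(i-Pr)2 (1.1 equiv), THF, −78 °C; DMPU, −78 → 0 °C, 0.02 M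
Reagents that add atoms: lithium diisopropylamide, [Li+].CC(C)[N-]C(C)C (its lithium stays only in 3)
Why: Kinetic deprotonation at the α′-CH2 (C-9) gives the cross-conjugated enolate, which closes the four-membered ring by intramolecular allylic displacement (4-exo-tet enolate alkylation; SN2 and SN2′ give the same product); C-9 forms cis to C-1 because the tether reaches only one enolate face, and O-alkylation would need a bridgehead enol ether.

**Step 3**
Reactants: 4 (1R,6R)-3-methyl-7-methylidenebicyclo[4.2.0]oct-3-en-2-one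
Product: 7 (1R,3R,6R)-3-[3-chloro-1-(phenylsulfanyl)propyl]-3-methyl-7-methylidenebicyclo[4.2.0]octan-2-one (both epimers at the sulfur-bearing carbon), via lithium enolate 5 (not isolated), via trimethylsilyl enol ether 6 (not isolated)
Conditions: LiBH(s-Bu)3, THF, −78 °C; Me3SiCl, −78 → 0 °C; then PhSCH(Cl)CH2CH2Cl [from PhS(CH2)3Cl + NCS, CCl4], ZnBr2 (10 mol %), CH2Cl2, 0 °C
Reagents that add atoms: lithium tri-sec-butylborohydride, [Li+].CCC(C)[BH-](C(C)CC)C(C)CC (its lithium stays only in 5); chlorotrimethylsilane, C[Si](C)(C)Cl (its silyl group stays only in 6); 1,3-dichloro-1-(phenylsulfanyl)propane, ClCCC(Cl)Sc1ccccc1 (made in the flask from 3-chloropropyl phenyl sulfide, ClCCCSc1ccccc1, and N-chlorosuccinimide, O=C1CCC(=O)N1Cl)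
Why: 1,4-Reduction gives the regiodefined C-4/C-8 enolate, whose silyl enol ether is alkylated at C-4 by the thionium ion (ZnBr2-catalysed phenylthioalkylation of a silyl enol ether, good for quaternary centres); the new centres at C-4 (formed anti to the cyclobutane) and C-5 are both destroyed in step 8, so their configuration is irrelevant.

**Step 4**
Reactants: 8 (R)-α-hydroxy-γ-butyrolactone
Product: 9 (3R)-4-methylpentane-1,3,4-triol
Conditions: MeMgBr (3.5 equiv), THF, 0 → 25 °C; aq. NH4Cl
Reagents that add atoms: methylmagnesium bromide, C[Mg]Br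
Why: Double Grignard addition to the lactone carbonyl gives the tertiary carbinol; the α-alkoxide formed first blocks enolisation, so the bought C-14 centre is kept.

**Step 5**
Reactants: 9 (3R)-4-methylpentane-1,3,4-triol
Product: 10 (3R)-5-iodo-2-methylpentane-2,3-diol
Conditions: I2, PPh3, imidazole, THF/MeCN, 0 °C
Reagents that add atoms: iodine, II
Why: Appel-type iodination is selective for the primary hydroxyl over the hindered secondary and the tertiary one; the product is kept cold and used at once to avoid oxolane formation.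

**Step 6**
Reactants: 10 (3R)-5-iodo-2-methylpentane-2,3-diol
Product: 11 (3R)-2-hydroxy-5-iodo-2-methylpentan-3-yl acetate
Conditions: Ac2O, pyridine, 0 → 25 °C
Reagents that add atoms: acetic anhydride, CC(=O)OC(C)=O
Why: Standard acylation esterifies the secondary alcohol only; the tertiary alcohol does not react without forcing conditions.

**Step 7**
Reactants: 7 (1R,3R,6R)-3-[3-chloro-1-(phenylsulfanyl)propyl]-3-methyl-7-methylidenebicyclo[4.2.0]octan-2-one; 11 (3R)-2-hydroxy-5-iodo-2-methylpentan-3-yl acetate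
Product: 12 (3R)-5-{(1R,3R,6R,7R)-3-[3-chloro-1-(phenylsulfanyl)propyl]-3,7-dimethyl-2-oxobicyclo[4.2.0]octan-7-yl}-2-hydroxy-2-methylpentan-3-yl acetate
Conditions: Mn(dpm)3 (20 mol %), Ni(acac)2 (5 mol %), PhSiH3, K2CO3, 1,2-dichloroethane/propylene carbonate, 25 °C
Reagents that add atoms: none
Why: Branch-selective hydroalkylation by metal-hydride hydrogen-atom transfer with nickel co-catalysis: Mn–H gives H• to the exocyclic CH2 (which becomes the C-11 methyl), and the tertiary cyclobutyl radical is joined to the alkyl group of 11 at nickel on the convex face (syn to H-1, anti to C-2), which sets quaternary C-11 as R under control of the carvone-derived C-1; the alkyl chloride and sulfide are inert.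

**Step 8**
Reactants: 12 (3R)-5-{(1R,3R,6R,7R)-3-[3-chloro-1-(phenylsulfanyl)propyl]-3,7-dimethyl-2-oxobicyclo[4.2.0]octan-7-yl}-2-hydroxy-2-methylpentan-3-yl acetate
Product: 15 (3R)-5-[(1R,4Z,9S,11R)-4,11-dimethyl-8-oxobicyclo[7.2.0]undec-4-en-11-yl]-2-hydroxy-2-methylpentan-3-yl acetate, via primary iodide 13 (not isolated), via cis-fused ring-expanded ketone 14 (not isolated)
Conditions: NaI, acetone, 56 °C; evaporate; (Bu3Sn)2 (1.1 equiv), hν (sunlamp, Pyrex), PhH, 80 °C; then DBU, 60 °C
Reagents that add atoms: sodium iodide, [Na+].[I-] (its iodine stays only in 13)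
Why: Proposed new method: a light-driven, non-reductive Dowd–Beckwith-type three-carbon ring expansion ended by loss of a thiyl radical – Bu3Sn• (from Sn–Sn photolysis) takes iodine from 13, the primary C-7 radical adds to the C-8 carbonyl carbon through a five-membered transition state, the bicyclic alkoxy radical cleaves the C-4–C-8 ring-fusion bond to the tertiary C-4 radical, and this expels PhS• from C-5 to give the trisubstituted olefin irreversibly (no hydrogen donor is present, so premature reduction cannot compete), while PhS• regenerates Bu3Sn• from the distannane and equilibrates the olefin to the less strained Z isomer by reversible addition, and DBU finally epimerises C-9 (α to the ketone) to the more stable trans ring fusion under control of C-1; the closest known reaction types are the Bu3SnH-mediated Dowd–Beckwith expansion of β-keto esters and distannane/hν chains that end by β-scission of a phenylthio group.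

**Step 9**
Reactants: 15 (3R)-5-[(1R,4Z,9S,11R)-4,11-dimethyl-8-oxobicyclo[7.2.0]undec-4-en-11-yl]-2-hydroxy-2-methylpentan-3-yl acetate
Product: 16 (3R)-5-[(1R,4Z,9S,11R)-4,11-dimethyl-8-methylidenebicyclo[7.2.0]undec-4-en-11-yl]-2-hydroxy-2-methylpentan-3-yl acetate
Conditions: Zn, CH2Br2, TiCl4, THF/CH2Cl2, 0 → 25 °C
Reagents that add atoms: dibromomethane, BrCBr
Why: Takai–Lombardo methylenation uses a non-basic titanium methylidene reagent, so the hindered enolisable ketone is converted without epimerising C-9 and without touching the acetate.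

**Step 10**
Reactants: 16 (3R)-5-[(1R,4Z,9S,11R)-4,11-dimethyl-8-methylidenebicyclo[7.2.0]undec-4-en-11-yl]-2-hydroxy-2-methylpentan-3-yl acetate
Product: 17 CNP0157071.2
Conditions: mCPBA (1.05 equiv), NaHCO3, CH2Cl2, 0 °C
Reagents that add atoms: 3-chloroperoxybenzoic acid, OOC(=O)c1cccc(Cl)c1
Why: Prilezhaev epoxidation picks the more electron-rich trisubstituted Z olefin over the 1,1-disubstituted one and adds syn, so both centres are set together as the cis-epoxide; attack is expected on the peripheral face, the same side of C-4 that the parent E olefin (caryophyllene) offers when it gives its 4R oxide, which here means 4R,5S, though this face selectivity is not secure.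

## Compound list

1 | (R)-(−)-carvone, (5R)-2-methyl-5-(prop-1-en-2-yl)cyclohex-2-en-1-one | CC1=CC[C@H](CC1=O)C(C)=C | starting material
2 | (5R)-5-(3-chloroprop-1-en-2-yl)-2-methylcyclohex-2-en-1-one (10-chlorocarvone) | CC1=CC[C@H](CC1=O)C(=C)CCl | intermediate
3 | lithium (3R)-3-(3-chloroprop-1-en-2-yl)-6-methylcyclohexa-1,5-dien-1-olate | [Li+].[O-]C1=C[C@@H](CC=C1C)C(=C)CCl | intermediate (not isolated)
4 | (1R,6R)-3-methyl-7-methylidenebicyclo[4.2.0]oct-3-en-2-one (cis-fused) | CC1=CC[C@H]2C(=C)C[C@H]2C1=O | intermediate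
5 | lithium (1R,6R)-3-methyl-7-methylidenebicyclo[4.2.0]oct-2-en-2-olate | [Li+].CC1=C([O-])[C@@H]2CC(=C)[C@@H]2CC1 | intermediate (not isolated)
6 | trimethyl{[(1R,6R)-3-methyl-7-methylidenebicyclo[4.2.0]oct-2-en-2-yl]oxy}silane | CC1=C(O[Si](C)(C)C)[C@@H]2CC(=C)[C@@H]2CC1 | intermediate (not isolated)
7 | (1R,3R,6R)-3-[3-chloro-1-(phenylsulfanyl)propyl]-3-methyl-7-methylidenebicyclo[4.2.0]octan-2-one (both epimers at the sulfur-bearing carbon) | C[C@@]1(C(CCCl)Sc2ccccc2)CC[C@H]2C(=C)C[C@H]2C1=O | intermediate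
8 | (R)-α-hydroxy-γ-butyrolactone, (3R)-3-hydroxyoxolan-2-one | O=C1OCC[C@H]1O | starting material
9 | (3R)-4-methylpentane-1,3,4-triol | OCC[C@@H](O)C(C)(C)O | intermediate
10 | (3R)-5-iodo-2-methylpentane-2,3-diol | ICC[C@@H](O)C(C)(C)O | intermediate
11 | (3R)-2-hydroxy-5-iodo-2-methylpentan-3-yl acetate | ICC[C@@H](OC(C)=O)C(C)(C)O | intermediate
12 | (3R)-5-{(1R,3R,6R,7R)-3-[3-chloro-1-(phenylsulfanyl)propyl]-3,7-dimethyl-2-oxobicyclo[4.2.0]octan-7-yl}-2-hydroxy-2-methylpentan-3-yl acetate | C[C@@]1(C(CCCl)Sc2ccccc2)CC[C@H]2[C@](C)(CC[C@@H](OC(C)=O)C(C)(C)O)C[C@H]2C1=O | intermediate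
13 | (3R)-2-hydroxy-5-{(1R,3R,6R,7R)-3-[3-iodo-1-(phenylsulfanyl)propyl]-3,7-dimethyl-2-oxobicyclo[4.2.0]octan-7-yl}-2-methylpentan-3-yl acetate | C[C@@]1(C(CCI)Sc2ccccc2)CC[C@H]2[C@](C)(CC[C@@H](OC(C)=O)C(C)(C)O)C[C@H]2C1=O | intermediate (not isolated)
14 | (3R)-5-[(1R,4Z,9R,11R)-4,11-dimethyl-8-oxobicyclo[7.2.0]undec-4-en-11-yl]-2-hydroxy-2-methylpentan-3-yl acetate (cis ring fusion) | C/C1=C/CCC(=O)[C@@H]2C[C@@](C)(CC[C@@H](OC(C)=O)C(C)(C)O)[C@@H]2CC1 | intermediate (not isolated)
15 | (3R)-5-[(1R,4Z,9S,11R)-4,11-dimethyl-8-oxobicyclo[7.2.0]undec-4-en-11-yl]-2-hydroxy-2-methylpentan-3-yl acetate (trans ring fusion) | C/C1=C/CCC(=O)[C@H]2C[C@@](C)(CC[C@@H](OC(C)=O)C(C)(C)O)[C@@H]2CC1 | intermediate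
16 | (3R)-5-[(1R,4Z,9S,11R)-4,11-dimethyl-8-methylidenebicyclo[7.2.0]undec-4-en-11-yl]-2-hydroxy-2-methylpentan-3-yl acetate | C/C1=C/CCC(=C)[C@H]2C[C@@](C)(CC[C@@H](OC(C)=O)C(C)(C)O)[C@@H]2CC1 | intermediate
17 | CNP0157071.2, (3R)-2-hydroxy-2-methyl-5-[(1R,4R,6S,10S,12R)-4,12-dimethyl-9-methylidene-5-oxatricyclo[8.2.0.0^{4,6}]dodecan-12-yl]pentan-3-yl acetate | C=C1CC[C@@H]2O[C@]2(C)CC[C@@H]2[C@@H]1C[C@@]2(C)CC[C@@H](OC(C)=O)C(C)(C)O | target

## Step count

Total: 10 steps. Longest linear sequence: 7 steps (1 → 17 through steps 1, 2, 3, 7, 8, 9, 10); iodide 11 is made in a 3-step side branch (steps 4–6).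

## Steps most likely to fail

**Step 8 (the proposed ring expansion).** The C-7 radical may be lost before it adds to the carbonyl, or the alkoxy radical may revert. The fallback is the known hydroxy-sulfonate (Grob) fragmentation of a cyclobutane-fused hydrindanol. It sets out from 4 and comes back at 14, which DBU then takes to 15 as in step 8.
- Conjugate reduction of 4 with LiBH(s-Bu)3 (THF, −78 °C) and aldol addition of enolate 5 to 3-chloropropanal gives (1R,3S,6R)-3-(3-chloro-1-hydroxypropyl)-3-methyl-7-methylidenebicyclo[4.2.0]octan-2-one F3 (both carbinol epimers).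
- Hydroalkylation with 11 under the conditions of step 7 gives (3R)-5-[(1R,3S,6R,7R)-3-(3-chloro-1-hydroxypropyl)-3,7-dimethyl-2-oxobicyclo[4.2.0]octan-7-yl]-2-hydroxy-2-methylpentan-3-yl acetate F4.
- NaI in acetone gives (3R)-2-hydroxy-5-[(1R,3S,6R,7R)-3-(1-hydroxy-3-iodopropyl)-3,7-dimethyl-2-oxobicyclo[4.2.0]octan-7-yl]-2-methylpentan-3-yl acetate F5.
- SmI2/HMPA in THF closes the five-membered ring by intramolecular Barbier addition of C-7 to the C-8 ketone, giving (3R)-5-[1,9-dihydroxy-4,8-dimethyltricyclo[6.3.0.0^{2,5}]undecan-4-yl]-2-hydroxy-2-methylpentan-3-yl acetate F6 (tertiary hydroxyl cis to the C-4 methyl).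
- MsCl/pyridine sulfonylates only the secondary hydroxyl, giving (3R)-2-hydroxy-5-[1-hydroxy-9-(methanesulfonyloxy)-4,8-dimethyltricyclo[6.3.0.0^{2,5}]undecan-4-yl]-2-methylpentan-3-yl acetate F7.
- t-BuOK in THF at 0 °C fragments the C-4–C-8 bond anti to the mesylate. The epimer with the mesylate trans to the C-4 methyl gives 14 directly; the other gives (3R)-5-[(1R,4E,9R,11R)-4,11-dimethyl-8-oxobicyclo[7.2.0]undec-4-en-11-yl]-2-hydroxy-2-methylpentan-3-yl acetate F8, which PhSSPh/hν isomerises to 14.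

**Step 2 (four-membered ring closure).** The α′-enolate can equilibrate to the extended dienolate, which would close a six-membered ring (a bicyclo[2.2.2]octenone) instead. The fallback removes the enone first, so that no dienolate exists. It sets out from 2 and comes back at 6.
- LiBH(s-Bu)3 in THF at −78 °C with a MeOH quench at −78 °C gives (5R)-5-(3-chloroprop-1-en-2-yl)-2-methylcyclohexan-1-one F1 (both C-2 epimers).
- LiN(i-Pr)2 then forms the kinetic, less substituted enolate at the only CH2 next to the carbonyl, and the same displacement gives (1R,6R)-3-methyl-7-methylidenebicyclo[4.2.0]octan-2-one F2.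
- Me3SiCl/NaI/Et3N in MeCN (thermodynamic conditions) gives the tetrasubstituted silyl enol ether, which is 6; the route continues with the thioalkylation half of step 3.

**Step 10 (facial selectivity of the epoxidation).** If the peracid prefers the other face of the Z olefin, the oxygen is delivered from the opposite side through a halohydrin. The fallback sets out from 16 and comes back at 17.
- NBS in THF/H2O at 0 °C forms the bromonium ion on the face the peracid prefers and water opens it anti at the tertiary C-4, giving (3R)-5-[(1R,4R,5R,9S,11R)-5-bromo-4-hydroxy-4,11-dimethyl-8-methylidenebicyclo[7.2.0]undecan-11-yl]-2-hydroxy-2-methylpentan-3-yl acetate F9.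
- DBU in CH2Cl2 closes the oxirane with inversion at C-5 to give 17.

## Further compounds

F1 | step 2 | (5R)-5-(3-chloroprop-1-en-2-yl)-2-methylcyclohexan-1-one (C-2 epimers) | CC1CC[C@H](CC1=O)C(=C)CCl
F2 | step 2 | (1R,6R)-3-methyl-7-methylidenebicyclo[4.2.0]octan-2-one (C-3 epimers) | CC1CC[C@H]2C(=C)C[C@H]2C1=O
F3 | step 8 | (1R,3S,6R)-3-(3-chloro-1-hydroxypropyl)-3-methyl-7-methylidenebicyclo[4.2.0]octan-2-one (carbinol epimers) | C[C@@]1(C(O)CCCl)CC[C@H]2C(=C)C[C@H]2C1=O
F4 | step 8 | (3R)-5-[(1R,3S,6R,7R)-3-(3-chloro-1-hydroxypropyl)-3,7-dimethyl-2-oxobicyclo[4.2.0]octan-7-yl]-2-hydroxy-2-methylpentan-3-yl acetate | C[C@@]1(C(O)CCCl)CC[C@H]2[C@](C)(CC[C@@H](OC(C)=O)C(C)(C)O)C[C@H]2C1=O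
F5 | step 8 | (3R)-2-hydroxy-5-[(1R,3S,6R,7R)-3-(1-hydroxy-3-iodopropyl)-3,7-dimethyl-2-oxobicyclo[4.2.0]octan-7-yl]-2-methylpentan-3-yl acetate | C[C@@]1(C(O)CCI)CC[C@H]2[C@](C)(CC[C@@H](OC(C)=O)C(C)(C)O)C[C@H]2C1=O
F6 | step 8 | (3R)-5-[1,9-dihydroxy-4,8-dimethyltricyclo[6.3.0.0^{2,5}]undecan-4-yl]-2-hydroxy-2-methylpentan-3-yl acetate (1-OH cis to 8-CH3; C-9 epimers) | C[C@@]12CC[C@H]3[C@](C)(CC[C@@H](OC(C)=O)C(C)(C)O)C[C@H]3[C@]1(O)CCC2O
F7 | step 8 | (3R)-2-hydroxy-5-[1-hydroxy-9-(methanesulfonyloxy)-4,8-dimethyltricyclo[6.3.0.0^{2,5}]undecan-4-yl]-2-methylpentan-3-yl acetate | C[C@@]12CC[C@H]3[C@](C)(CC[C@@H](OC(C)=O)C(C)(C)O)C[C@H]3[C@]1(O)CCC2OS(C)(=O)=O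
F8 | step 8 | (3R)-5-[(1R,4E,9R,11R)-4,11-dimethyl-8-oxobicyclo[7.2.0]undec-4-en-11-yl]-2-hydroxy-2-methylpentan-3-yl acetate | C/C1=C\CCC(=O)[C@@H]2C[C@@](C)(CC[C@@H](OC(C)=O)C(C)(C)O)[C@@H]2CC1
F9 | step 10 | (3R)-5-[(1R,4R,5R,9S,11R)-5-bromo-4-hydroxy-4,11-dimethyl-8-methylidenebicyclo[7.2.0]undecan-11-yl]-2-hydroxy-2-methylpentan-3-yl acetate | C=C1CC[C@@H](Br)[C@](C)(O)CC[C@@H]2[C@@H]1C[C@@]2(C)CC[C@@H](OC(C)=O)C(C)(C)O
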